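(The numbers in the tables were computed with constants of no real substance; noise was put on by code.)

Late in both earlier runs Q was still falling along a nearly straight line, so I started there, from these charges and readings.

the same everywhere: E 200 mM (held)
- zeta: Q 1 M; Z 2.1 M; run made earlier
- gamma: Q 1.5 M; Z 1.5 M; run made earlier
- flask: Q 1.0 M; Z 1.50 M; time 50 min

| run | time / min | Q / % | X / % |
|---|---|---|---|
| zeta | 1.50 | 98.4 | 0.1 |
| zeta | 5.00 | 95.8 | 3.4 |
| zeta | 8.00 | 92.2 | 8.0 |
| zeta | 12.0 | 87.8 | 10.3 |
| zeta | 20.0 | 81.7 | 20.2 |
| zeta | 25.0 | 74.0 | 26.5 |
| zeta | 30.0 | 67.1 | 31.6 |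
| gamma | 2.50 | 99.1 | 0.5 |
| gamma | 8.00 | 95.1 | 4.7 |
| gamma | 15.0 | 88.9 | 11.1 |
| gamma | 20.0 | 84.7 | 15.8 |
| gamma | 30.0 | 75.0 | 24.9 |

(standard deviation of a reading: 1 percentage point)

* part of the Q that has reacted at 50 min
* share of the unused J that is free and not bound as D, at 50 min

- what is said of G includes D
- at the start none of J is dissolved
- on the list of suspects stand: Q + J -> X + G; J + G <-> D; Z + G -> L; E <-> J
- the earlier runs do not show how much of J is bound; that part of a forecast is a guess

My quantity is the throughput u, the concentration of Q used divided by the time since the start: 11.0 mM min⁻¹ in the zeta run at 30.0 min, and 12.5 mM min⁻¹ in the gamma run at 30.0 min. Gamma held 1.50 times the cQ of zeta, yet its throughput was 1.14 times as large, so cQ moved the rate weakly, though Z differed between the runs too.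

Then I ran the flask through slowly. At the start cJ was zero, so Q + J had to wait for E to feed J in; the zeta run showed that lag, with X at 0.1% after 1.50 min. In the middle I expected J to be fed and used side by side while G built up, partly held as D and partly removed by Z, giving a nearly zero-order stretch in Q. Towards 50 min the falling cQ should bend the line down, while the early lag had pulled u low, and I let these two cancel. The flask had the cQ of zeta, so I reckoned u·t/cQ = 54.8%. I could not read the effect of its Z charge, and the readings did not show bound J.

The forecast stood lower than my reckoning: 50% reacted (41% to 62%) and 65% of the unused J free (25% to 95%), with the remark “Both runs are almost linear in time, with a slight speed-up and a short early lag.”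

The flask gave 52.5% reacted and 70.3% free, the second 5.3 percentage points above the forecast.

    Q + J → X + G (k = 0.256 M⁻¹ min⁻¹)
    J + G ⇌ D, settled at all times (K = 4.10 M⁻¹)
    Z + G → L (k = 0.0790 M⁻¹ min⁻¹)
    E ⇌ J, rate k4*(csat - [J]) (kL = 0.0898 min⁻¹)

Moving the Z charge from zeta's to the flask's left the Q used at the time of zeta's last reading, without the scatter, at 31.7%, against 32.0%. The flask's own throughput came to 10.5 mM min⁻¹, against u = 11.0 mM min⁻¹.

A neighbour flask held 1.7 M of Q, with the flask's Z and time. The gamma throughput, from a run with that Z charge, gives 36.8% reacted there, and the computed result was 38.4%.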